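## The problem

(−)-Cubebininolide (11) is a single γ-butyrolactone ring (O1, C2 carbonyl, C3, C4, C5) with nothing fused or bridged. The task is therefore to build the four-carbon chain C2–C3–C4–C5 with two identical 3,4,5-trimethoxybenzyl arms on C3 and C4, and to fix the two adjacent stereocentres as 3R,4R (arms trans). C3 lies α to the carbonyl and can be epimerised, so it can be steered by C4 toward the favoured trans arrangement; C4 has no acidic hydrogen and must be set absolutely. A route that fixes both centres by mechanism does not depend on that equilibrium. The groups that limit the reagents are the two electron-rich trimethoxyarenes (strong electrophiles, strong oxidants, ether-cleaving Lewis acids), the lactone and any anhydride precursor (hydroxide, alkoxide), and the base-labile C3–H. The enabling feature is a hidden symmetry: C3 and C4 each carry one benzyl arm and one carboxyl-level carbon, C2 as C=O and C5 as CH2–O. Raising C5 to the carbonyl level gives the trans-2,3-dibenzylsuccinic anhydride 9, which has a C2 axis through the ring oxygen and the midpoint of C3–C4 and hence two homotopic carbonyl groups. That anhydride is, atom for atom, the trans-oxirane 6 plus two molecules of carbon monoxide (7).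

## Retrosynthesis

**11 to 9 (through 10).** No skeletal bond is cut first: the C5 methylene is traced back to a second carbonyl group, which turns the lactone into anhydride 9. In the forward sense the ring opens to hydroxy acid 10 and recloses. The neighbouring cuts (removing the C3 arm by enolate benzylation, or removing both aryl groups) keep the two halves different and need separate control of C3 and C4. Going to 9 makes the halves identical, so every earlier operation can be run twice in one flask. The forward reaction must put two hydrides on one carbonyl and stop at the lactone; the carbonyls are homotopic, so there is no regiochemical question, and the stereocentres are not touched.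

**9 to 6 and two molecules of 7 (through 8).** Four bonds are cut together: C3–C2, C4–C5 and both acyl–oxygen bonds. The oxirane oxygen of 6 becomes the bridging oxygen of 9. Other ways to 9 (oxidative coupling of two arylpropanoate enolates, or alkylation chemistry) need stoichiometric chiral auxiliaries and carry the carboxyl carbons from the start. The carbonylative cut removes every carboxyl carbon, leaves a precursor with one functional group, and keeps the C2 axis. The forward reaction must open a C–O bond twice by SN2 attack with inversion, once on 6 and once on the cis-β-lactone 8. A trans-oxirane then gives a trans-anhydride, and S,S-6 gives R,R-9, because each departing oxygen is replaced from the opposite side by an acyl carbon of the same top priority. CO insertion must also outrun β-hydride elimination.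

**6 to 5.** The two C–O bonds of the oxirane are cut, leading to the E-alkene 5, whose two faces are enantiotopic. A reagent-controlled oxygen transfer from a chiral dioxirane is the one-step answer, and E-1,2-disubstituted alkenes are its best substrates. A dihydroxylation followed by ring closure with double inversion would reach the same oxirane in more operations. The forward reaction must pick one face. The common D-fructose-derived ketone gives R,R-oxiranes from alkenes of this type, so its mirror image is needed.

**5 to two molecules of 4.** The C=C bond is cut, giving two molecules of allylarene 4. Metathesis homodimerisation fits a symmetric alkene: there is no cross-selectivity problem, and only a volatile two-carbon by-product is lost. The forward reaction must deliver the E isomer (favoured at equilibrium, to be completed by crystallisation) without moving the double bond into conjugation.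

**4 to 1 and 2 (through 3).** The aryl–CH2 bond is cut. Aryl bromide 1 becomes Grignard reagent 3, which is allylated by allyl bromide 2. Both are catalogue compounds and the coupling has no selectivity issue.

## Roads not taken

**Alternative 1:** The bonds from C3 and C4 to the two future benzylic carbons are cut. The C2–C3–C4–C5 unit comes from diethyl fumarate A1 and the benzylic carbons from the termini of buta-1,3-diene A2.

- **Key step.** A Diels–Alder reaction of A1 with A2 under a chiral cationic oxazaborolidine (activated by HNTf2) gives diethyl (1R,2R)-cyclohex-4-ene-1,2-dicarboxylate A3. The ring alkene of A3 is then cleaved oxidatively, its two carbons are discarded, and the aryl groups are attached to the remaining CH2 carbons by twofold decarboxylative arylation.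
- **Merits.** The trans relationship in A3 is inherited from the geometry of A1, which is a pure E compound. The absolute configuration comes from a well-studied catalyst, and A1 and A2 are very cheap feedstocks.
- **Weak points.** A six-membered ring is built only to remove two of its carbons. After cleavage of A3 the molecule has four carboxyl-level groups; two must undergo radical decarboxylative coupling on one substrate while the two esters survive. The esters must then be hydrolysed (with risk to the α-centres), closed to 9 and reduced. This is at least seven operations.
- **Comparison.** This road is stronger in one respect: its relative configuration never depends on the isomeric purity of a metathesis product. The chosen plan sets against this the crystallisation of 5, two fewer steps, and the fact that all atoms of 6 and 7 end up in 9.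

**Alternative 2:** The two aryl–CH2 bonds are cut.

- **Key step.** The bis(8-quinolyl)amide (2R,3R)-2,3-dimethyl-N1,N4-di(quinolin-8-yl)succinamide A4 is arylated at both methyl groups with 5-iodo-1,2,3-trimethoxybenzene A5 under Pd(OAc)2 and AgOAc. This gives (2R,3R)-N1,N4-di(quinolin-8-yl)-2,3-bis(3,4,5-trimethoxybenzyl)succinamide A6.
- **Merits.** The aryl groups enter last from A5, so analogues are easy. The skeleton and both stereocentres are present from the start in A4, and no pressure equipment is needed.
- **Weak points.** The enantiopure dimethylsuccinic acid behind A4 is not a commodity. Two bidentate directing groups on one short chain can tie up palladium unproductively. Each methyl group can be arylated more than once by A5. The α-C–H bonds may epimerise at the temperatures such arylations need. The two robust amides of A6 must be cleaved without epimerisation before ring closure and reduction. Silver is used stoichiometrically.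
- **Comparison.** This road is better in modularity. The chosen plan needs no auxiliary, sets the configuration catalytically, and is shorter once the supply of A4 and the removal of the directing groups from A6 are counted.

**Alternative 3:** The aryl–CH2 bond of the C4 arm and the C3–CH2 bond are cut.

- **Key step.** Grignard reagent 3 with CuI opens the cyclopropane CH2 of the bicyclic lactone ester methyl (1S,5R)-2-oxo-3-oxabicyclo[3.1.0]hexane-1-carboxylate A7 by homoconjugate addition. The resulting enolate is trapped with 5-(bromomethyl)-1,2,3-trimethoxybenzene A8 to give methyl (3R,4R)-2-oxo-3,4-bis(3,4,5-trimethoxybenzyl)tetrahydrofuran-3-carboxylate A9. Dealkoxycarbonylation of A9 then gives 11.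
- **Merits.** It is very short. C4 comes from the enantiopure building block A7, and no pressure equipment or custom catalyst is needed.
- **Weak points.** A stabilised, poorly nucleophilic enolate must be alkylated to a quaternary carbon next to a tertiary centre in the same flask. Unconsumed 3 and copper compete for A8, and Grignard attack on the lactone or ester carbonyl of A7 competes with cyclopropane opening. The C3 configuration of A9 is lost on decarboxylation, so the final C3 centre rests on protonation and equilibration toward trans. Two different aryl building blocks are needed.
- **Comparison.** This road is shorter than the chosen plan and operationally simpler. The chosen plan sets against this that both stereocentres are fixed by stereospecific bond formation, and that one aryl building block serves twice through symmetric intermediates.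

Key step: step 4

Assumption: the two catalysts that are not catalogue items, the L-series epoxidation ketone (from L-sorbose) and [(ClTPP)Al(THF)2][Co(CO)4] (from (ClTPP)AlCl and NaCo(CO)4), are prepared separately and are not counted as steps.

## Route

Step 1
Reactants: 1 5-bromo-1,2,3-trimethoxybenzene; 2 allyl bromide (3-bromoprop-1-ene)
Product: 4 5-allyl-1,2,3-trimethoxybenzene (elemicin), via aryl Grignard reagent 3 (not isolated)
Conditions: Mg, I2 (cat.), THF, reflux; then 2, CuI (5 mol %), 0 °C to rt
Reagents that add atoms: magnesium, [Mg] (held in intermediate 3 only, lost again as MgBr2 on coupling)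
Why: Magnesium insertion gives the aryl Grignard reagent 3, and copper-catalysed coupling of an aryl Grignard reagent with allyl bromide (Grignard allylation) is a standard route to allylarenes; the aryl methyl ethers are inert and no stereocentre is formed.

Step 2
Reactants: 4 5-allyl-1,2,3-trimethoxybenzene (two molecules)
Product: 5 (E)-1,4-bis(3,4,5-trimethoxyphenyl)but-2-ene
Conditions: second-generation Grubbs catalyst (H2IMes)(PCy3)Cl2Ru=CHPh (2 mol %), 1,4-benzoquinone (10 mol %), CH2Cl2, 40 °C, Ar sweep; recrystallisation
Reagents that add atoms: none
Why: Olefin metathesis homodimerisation of a terminal allylarene: loss of ethylene drives the reaction and secondary metathesis moves the product toward the more stable E isomer, which is expected to be freed of the minor Z isomer by recrystallisation. 1,4-Benzoquinone intercepts ruthenium hydrides and so holds back migration of the double bond into conjugation with the ring.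

Step 3
Reactants: 5 (E)-1,4-bis(3,4,5-trimethoxyphenyl)but-2-ene
Product: 6 (2S,3S)-2,3-bis(3,4,5-trimethoxybenzyl)oxirane (trans)
Conditions: L-fructose-derived Shi ketone (1,2:4,5-di-O-isopropylidene-β-L-erythro-2,3-hexodiulo-2,6-pyranose, 30 mol %), KHSO5 (as 2KHSO5·KHSO4·K2SO4), K2CO3, Bu4NHSO4 (cat.), MeCN–CH2(OMe)2/aq. Na2B4O7–Na2EDTA buffer (pH 10.5), 0 °C
Reagents that add atoms: potassium peroxymonosulfate (KHSO5), [K+].[O-]S(=O)(=O)OO
Why: Shi epoxidation: the chiral dioxirane formed in situ from the ketone and KHSO5 transfers oxygen through a spiro transition state, and E-1,2-disubstituted alkenes are its best substrates. The D-fructose-derived ketone gives R,R-oxiranes from such alkenes, so its mirror image is used to set both stereocentres as S,S in one event; the buffered pH of 10.5 limits Baeyer–Villiger loss of the catalyst, and the mild dioxirane should leave the trimethoxyarenes alone at 0 °C.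

Step 4
Reactants: 6 (2S,3S)-2,3-bis(3,4,5-trimethoxybenzyl)oxirane; 7 carbon monoxide (two molecules)
Product: 9 (3R,4R)-3,4-bis(3,4,5-trimethoxybenzyl)dihydrofuran-2,5-dione (trans anhydride), via cis-β-lactone 8 (not isolated)
Conditions: [(ClTPP)Al(THF)2][Co(CO)4] (5 mol %; ClTPP = meso-tetrakis(4-chlorophenyl)porphyrinato), CO (60 bar), 1,4-dioxane, 90 °C
Reagents that add atoms: none
Why: Each CO enters by the same four events: the aluminium porphyrin cation binds the ring oxygen, [Co(CO)4]− opens the activated C–O bond from the rear (SN2, inversion), CO inserts into the new C–Co bond with retention at carbon, and the aluminium-bound oxygen nucleophile attacks the acylcobalt and releases [Co(CO)4]−. In the first pass the alkoxide closes the cis-β-lactone 8 (4-exo-trig); in the second pass the C4–O bond of 8 is opened and the carboxylate closes the anhydride (5-exo-trig), the only ring that remains. The closest known reaction is the double carbonylation of simple cis- and trans-2,3-dialkyloxiranes to the corresponding succinic anhydrides with this same ion pair; 1,2-disubstituted oxiranes react more slowly than terminal ones, hence the higher loading and temperature. Both new stereocentres are controlled by the substrate: each oxirane carbon is inverted exactly once, so S,S-6 gives R,R-9 and a trans-oxirane gives a trans-anhydride. The step needs stereospecificity and chemoselectivity but no regioselectivity, because the C2 axis of 6 makes its two C–O bonds equivalent and 8 has only one alkyl–oxygen bond to open. Stereospecificity rests on both carbons being secondary and not benzylic, so ionisation should not compete with direct displacement; chemoselectivity for insertion over β-hydride elimination to a ketone rests on the high CO pressure. 1,4-Dioxane is a donor weak enough not to block the lactone stage, which begins once the more basic oxirane has been consumed.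

Step 5
Reactants: 9 (3R,4R)-3,4-bis(3,4,5-trimethoxybenzyl)dihydrofuran-2,5-dione
Product: 11 (−)-cubebininolide, (3R,4R)-3,4-bis(3,4,5-trimethoxybenzyl)dihydrofuran-2(3H)-one, via hydroxy acid 10 (not isolated)
Conditions: NaBH4 (1 equiv), THF, 0 °C to rt; then 2 M HCl, rt
Reagents that add atoms: none
Why: Borohydride reduction of a cyclic anhydride to a γ-lactone: hydride adds to one carbonyl group, the ring opens to an aldehyde carboxylate that is reduced further to the salt of hydroxy acid 10, and acid closes the lactone. The two carbonyl groups of 9 are exchanged by the C2 axis, so only one lactone can form, and no bond to C3 or C4 is made or broken, so 3R,4R is carried over unchanged.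

## Compound list

1 | 5-bromo-1,2,3-trimethoxybenzene | COc1cc(Br)cc(OC)c1OC | starting material
2 | allyl bromide | C=CCBr | starting material
3 | (3,4,5-trimethoxyphenyl)magnesium bromide | COc1cc([Mg]Br)cc(OC)c1OC | intermediate
4 | 5-allyl-1,2,3-trimethoxybenzene (elemicin) | C=CCc1cc(OC)c(OC)c(OC)c1 | intermediate
5 | (E)-1,4-bis(3,4,5-trimethoxyphenyl)but-2-ene | COc1cc(C/C=C/Cc2cc(OC)c(OC)c(OC)c2)cc(OC)c1OC | intermediate
6 | (2S,3S)-2,3-bis(3,4,5-trimethoxybenzyl)oxirane | COc1cc(C[C@@H]2O[C@H]2Cc2cc(OC)c(OC)c(OC)c2)cc(OC)c1OC | intermediate
7 | carbon monoxide | [C-]#[O+] | starting material
8 | (3R,4S)-3,4-bis(3,4,5-trimethoxybenzyl)oxetan-2-one (cis-β-lactone) | COc1cc(C[C@@H]2OC(=O)[C@@H]2Cc2cc(OC)c(OC)c(OC)c2)cc(OC)c1OC | intermediate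
9 | (3R,4R)-3,4-bis(3,4,5-trimethoxybenzyl)dihydrofuran-2,5-dione | COc1cc(C[C@H]2C(=O)OC(=O)[C@@H]2Cc2cc(OC)c(OC)c(OC)c2)cc(OC)c1OC | intermediate
10 | (2R,3R)-4-hydroxy-2,3-bis(3,4,5-trimethoxybenzyl)butanoic acid | COc1cc(C[C@@H](CO)[C@@H](Cc2cc(OC)c(OC)c(OC)c2)C(=O)O)cc(OC)c1OC | intermediate
11 | (−)-cubebininolide, (3R,4R)-3,4-bis(3,4,5-trimethoxybenzyl)dihydrofuran-2(3H)-one | COc1cc(C[C@H]2COC(=O)[C@@H]2Cc2cc(OC)c(OC)c(OC)c2)cc(OC)c1OC | target

## Step count and risks

Total step count: 5. Longest linear sequence: 5 steps (1 to 4 to 5 to 6 to 9 to 11).

**Step 4 (key step).**
- **Risk.** The sequence may stall after the first CO insertion, because rear-side attack of [Co(CO)4]− at C4 of the cis-lactone 8 is hindered by the two benzyl groups. At the temperature needed to force it, the Lewis-acid-activated oxirane may isomerise to a ketone through β-hydride elimination, and the β-lactone may lose CO2. Participation of the electron-rich aryl ring in C–O cleavage would erode the stereospecificity.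
- **Fallback.** It sets out from oxirane 6 and comes back to the route at hydroxy acid 10, bypassing 9. Only the first carbonylation is asked of the cobalt catalyst: with the same ion pair in THF, a donor solvent that suppresses the lactone stage, and at lower temperature, 6 should stop at the cis-β-lactone 8, which is isolated. Vinylmagnesium bromide with CuBr·SMe2 in THF–Me2S at low temperature then opens 8 at C4 by alkyl–oxygen cleavage with inversion, the known mode of organocuprate attack on β-lactones. This gives (2R,3S)-2,3-bis(3,4,5-trimethoxybenzyl)pent-4-enoic acid F1. Ozonolysis of the vinyl group at −78 °C to an indicator end point, with NaBH4 work-up, turns it into CH2OH and delivers 10, which lactonises to 11 on acidification as in step 5. The vinyl group is a masked hydroxymethyl group, and C4 is inverted exactly as in the cobalt pathway, so the configuration of 11 is the same.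

**Step 2.**
- **Risk.** E selectivity is set only by the equilibrium and may be incomplete, and ruthenium hydrides may move the double bond into conjugation before metathesis, giving chain-shortened alkenes. Any Z-alkene that survives is carried faithfully by steps 3 and 4 into the cis (meso) series.
- **Fallback.** It sets out from bromide 1 through its Grignard reagent 3 and comes back at oxirane 6; it avoids the alkene altogether. CuI-catalysed attack of 3 (two molecules) on both terminal carbons of (2S,3S)-1,2:3,4-diepoxybutane, a tartaric-acid-derived reagent, leaves the two stereocentres untouched and gives (2S,3S)-1,4-bis(3,4,5-trimethoxyphenyl)butane-2,3-diol F2. A one-flask diol-to-epoxide sequence (Kolb–Sharpless) follows. MeC(OMe)3 with a trace of acid gives the cyclic orthoacetate (4S,5S)-2-methoxy-2-methyl-4,5-bis(3,4,5-trimethoxybenzyl)-1,3-dioxolane F3. AcBr opens it through the acetoxonium ion, with inversion at the carbon that takes bromide, to (2S,3R)-3-bromo-1,4-bis(3,4,5-trimethoxyphenyl)butan-2-yl acetate F4. K2CO3 in MeOH removes the acetate, and the alkoxide displaces bromide with a second inversion to give 6. Because the configuration then comes from the chiral pool, the same bypass would also serve if the enantiomeric purity from step 3 fell short.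

**Step 5.**
- **Risk.** Reduction may run on from the lactone stage to the 1,4-diol, or may be incomplete so that unreacted anhydride is hydrolysed to the diacid on acidification. The basic medium could epimerise the centre next to the transient aldehyde.
- **Fallback.** It sets out from 9 and comes back at 11. Methanolysis of 9 gives one half-ester, by symmetry: (2R,3R)-4-methoxy-4-oxo-2,3-bis(3,4,5-trimethoxybenzyl)butanoic acid F5. BH3·SMe2 in THF reduces the free acid selectively in the presence of the ester to methyl (2R,3R)-4-hydroxy-2,3-bis(3,4,5-trimethoxybenzyl)butanoate F6. F6 lactonises with a trace of TsOH, losing methanol, to give 11.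

## Further compounds

F1 | step 4 | (2R,3S)-2,3-bis(3,4,5-trimethoxybenzyl)pent-4-enoic acid | COc1cc(C[C@@H](C=C)[C@@H](Cc2cc(OC)c(OC)c(OC)c2)C(=O)O)cc(OC)c1OC
F2 | step 2 | (2S,3S)-1,4-bis(3,4,5-trimethoxyphenyl)butane-2,3-diol | COc1cc(C[C@H](O)[C@@H](O)Cc2cc(OC)c(OC)c(OC)c2)cc(OC)c1OC
F3 | step 2 | (4S,5S)-2-methoxy-2-methyl-4,5-bis(3,4,5-trimethoxybenzyl)-1,3-dioxolane | COc1cc(C[C@@H]2OC(C)(OC)O[C@H]2Cc2cc(OC)c(OC)c(OC)c2)cc(OC)c1OC
F4 | step 2 | (2S,3R)-3-bromo-1,4-bis(3,4,5-trimethoxyphenyl)butan-2-yl acetate | COc1cc(C[C@H](OC(C)=O)[C@H](Br)Cc2cc(OC)c(OC)c(OC)c2)cc(OC)c1OC
F5 | step 5 | (2R,3R)-4-methoxy-4-oxo-2,3-bis(3,4,5-trimethoxybenzyl)butanoic acid | COc1cc(C[C@@H](C(=O)OC)[C@@H](Cc2cc(OC)c(OC)c(OC)c2)C(=O)O)cc(OC)c1OC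
F6 | step 5 | methyl (2R,3R)-4-hydroxy-2,3-bis(3,4,5-trimethoxybenzyl)butanoate | COc1cc(C[C@@H](C(=O)OC)[C@@H](Cc2cc(OC)c(OC)c(OC)c2)CO)cc(OC)c1OC
A1 | alternative 1 | diethyl fumarate | CCOC(=O)/C=C/C(=O)OCC
A2 | alternative 1 | buta-1,3-diene | C=CC=C
A3 | alternative 1 | diethyl (1R,2R)-cyclohex-4-ene-1,2-dicarboxylate | CCOC(=O)[C@@H]1CC=CC[C@H]1C(=O)OCC
A4 | alternative 2 | (2R,3R)-2,3-dimethyl-N1,N4-di(quinolin-8-yl)succinamide | O=C(Nc1cccc2cccnc12)[C@H](C)[C@@H](C)C(=O)Nc1cccc2cccnc12
A5 | alternative 2 | 5-iodo-1,2,3-trimethoxybenzene | COc1cc(I)cc(OC)c1OC
A6 | alternative 2 | (2R,3R)-N1,N4-di(quinolin-8-yl)-2,3-bis(3,4,5-trimethoxybenzyl)succinamide | O=C(Nc1cccc2cccnc12)[C@H](Cc1cc(OC)c(OC)c(OC)c1)[C@@H](Cc1cc(OC)c(OC)c(OC)c1)C(=O)Nc1cccc2cccnc12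
A7 | alternative 3 | methyl (1S,5R)-2-oxo-3-oxabicyclo[3.1.0]hexane-1-carboxylate | O=C1OC[C@@H]2C[C@]12C(=O)OC
A8 | alternative 3 | 5-(bromomethyl)-1,2,3-trimethoxybenzene | COc1cc(CBr)cc(OC)c1OC
A9 | alternative 3 | methyl (3R,4R)-2-oxo-3,4-bis(3,4,5-trimethoxybenzyl)tetrahydrofuran-3-carboxylate (3-benzyl trans to 4-benzyl) | COc1cc(C[C@H]2COC(=O)[C@@]2(Cc2cc(OC)c(OC)c(OC)c2)C(=O)OC)cc(OC)c1OC
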